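**Plan**
1. Retrosynthesis: the cyclohexenone ring (C3a, C4, C5, C6, C7, C7a, benzofuranone locants) is opened at C3a–C4. The enabling feature is that this ring is a vinylogous ester (O1–C7a=C7–C6=O) whose gamma carbon is the quaternary C3a. In the open dienone 8, deprotonated at C3a, C3a and C4 are therefore the two ends of a 3-oxido-hexatriene.
2. Dienone 8 is cut at C5–C6 (1-methoxyvinyllithium + Weinreb amide), at C7–C7a (amide enolate + lactone carbonyl), at C3a–allyl and at C3–aryl, back to (S)-5-methylfuran-2(5H)-one.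
3. Forward: butenolide, aryl conjugate addition, allylation, Claisen-type condensation and dehydration (the oxygen ring is then complete as a 2-alkylidene-tetrahydrofuran), ketone formation, and base-induced closure of the carbocycle as the last ring.
4. Stereochemistry: C2 is bought (lactic acid pool). C3 is relayed from C2 (aryl enters anti to methyl). C3a is relayed from C3 and C5 is set by equilibration, both in the ring-closing step.

Key step: step 5

Assumption: (S)-5-methylfuran-2(5H)-one and (3,4,5-trimethoxyphenyl)magnesium bromide (THF solution) are taken as catalogue materials; the configuration at the allyl-bearing carbon of 5–8 is erased in step 5 and need not be uniform.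

**Step 1**
Reactants: 1 (S)-5-methylfuran-2(5H)-one; 2 (3,4,5-trimethoxyphenyl)magnesium bromide
Product: 4 (4S,5S)-5-methyl-4-(3,4,5-trimethoxyphenyl)dihydrofuran-2(3H)-one, via silyl ketene acetal 3 (not isolated)
Conditions: CuBr·SMe2 (10 mol%), Me3SiCl, THF, −78 to −40 °C; then 1 M HCl
Reagents that add atoms: none
Why: Copper-catalysed, Me3SiCl-accelerated conjugate addition of the aryl Grignard reagent to the butenolide should occur anti to the C5 methyl group, so hydrolysis of the silyl ketene acetal gives the trans-4,5-disubstituted lactone.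

**Step 2**
Reactants: 4 (4S,5S)-5-methyl-4-(3,4,5-trimethoxyphenyl)dihydrofuran-2(3H)-one
Product: 5 (3R,4S,5S)-5-methyl-3-(prop-2-en-1-yl)-4-(3,4,5-trimethoxyphenyl)dihydrofuran-2(3H)-one
Conditions: LiN(i-Pr)2, THF, −78 °C; allyl bromide, −78 to −30 °C
Reagents that add atoms: allyl bromide, C=CCBr
Why: Substrate-controlled alkylation of the lithium lactone enolate should place the allyl group anti to the neighbouring aryl group.

**Step 3**
Reactants: 5 (3R,4S,5S)-5-methyl-3-(prop-2-en-1-yl)-4-(3,4,5-trimethoxyphenyl)dihydrofuran-2(3H)-one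
Product: 7 (E)-2-[(3R,4S,5S)-5-methyl-3-(prop-2-en-1-yl)-4-(3,4,5-trimethoxyphenyl)dihydrofuran-2(3H)-ylidene]-N-methoxy-N-methylacetamide, via lactol amide 6 (not isolated)
Conditions: N-methoxy-N-methylacetamide, LiN(i-Pr)2 (2.5 equiv each), THF, −78 to −20 °C; H2O; crude, then p-TsOH·H2O (cat.), 4 Å MS, CH2Cl2, rt
Reagents that add atoms: N-methoxy-N-methylacetamide, CC(=O)N(C)OC
Why: Claisen-type addition of the amide enolate to the lactone carbonyl gives the lactol (in equilibrium with the hydroxy beta-keto amide), and acid-catalysed dehydration should give the conjugated exocyclic enol ether (vinylogous carbamate) as the thermodynamic isomer.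

**Step 4**
Reactants: 7 (E)-2-[(3R,4S,5S)-5-methyl-3-(prop-2-en-1-yl)-4-(3,4,5-trimethoxyphenyl)dihydrofuran-2(3H)-ylidene]-N-methoxy-N-methylacetamide
Product: 8 (E)-3-methoxy-1-[(3R,4S,5S)-5-methyl-3-(prop-2-en-1-yl)-4-(3,4,5-trimethoxyphenyl)dihydrofuran-2(3H)-ylidene]but-3-en-2-one
Conditions: methyl vinyl ether (excess), t-BuLi, THF, −78 to 0 °C; then 7, −78 to −40 °C; pH 7 phosphate buffer
Reagents that add atoms: methyl vinyl ether, COC=C
Why: Weinreb ketone synthesis, in which 1-methoxyvinyllithium adds once to the N-methoxy-N-methylamide through a chelated tetrahedral intermediate and buffered work-up should release the 1-methoxyvinyl ketone with its enol ether intact.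

**Step 5**
Reactants: 8 (E)-3-methoxy-1-[(3R,4S,5S)-5-methyl-3-(prop-2-en-1-yl)-4-(3,4,5-trimethoxyphenyl)dihydrofuran-2(3H)-ylidene]but-3-en-2-one
Product: 11 (2S,3R,3aR,5R)-5-methoxy-2-methyl-3a-(prop-2-en-1-yl)-3-(3,4,5-trimethoxyphenyl)-3,3a,4,5-tetrahydro-1-benzofuran-6(2H)-one (the target), via potassium trienolate 9 (not isolated), via potassium cyclohexadienolate 10 (not isolated)
Conditions: KOt-Bu (0.3 equiv), THF/t-BuOH (10:1), 0.01 M, 0 to 40 °C; then AcOH (0.3 equiv)
Reagents that add atoms: none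
Why: Proposed new method: KOt-Bu removes the only acidic proton of 8, the C3a–H gamma to the C6 carbonyl through the O1–C7a=C7 enol ether, and the cross-conjugated trienolate 9 (a 3-oxido-hexatriene C4=C5–C6(O−)=C7–C7a=C3a) should close by thermal disrotatory 6π electrocyclization, which can equally be read as a 6-endo-trig vinylogous Michael addition of C3a to C4, to give dienolate 10 that is protonated at C5 by t-BuOH with return of the base. The closest known reaction type is the oxido-accelerated electrocyclization of 3-oxido-hexatrienes made from cyclobutenones and alkenyllithiums, which close to cyclohexadienolates at or below room temperature; generation of such a trienolate by gamma-deprotonation of a 2-(acylmethylidene)tetrahydrofuran and closure onto a fully substituted terminus have not been shown. The cyclohexenone is the only ring closed, in the 6-endo (electrocyclic) mode through the C3a–C4 bond, while the oxygen ring stays intact. C3a is controlled by the C3 stereocenter: C4 should bond to the face of the planar dihydrofuran anti to the neighbouring aryl group, which leaves the allyl group cis to the aryl group. C5 is controlled thermodynamically: reversible enolization under the reaction conditions should leave the methoxy group equatorial and trans to the pseudoaxial allyl group, which avoids a 1,3-diaxial contact. The step needs the enolate geometry with C5 cis to C7a across C6=C7 and ring closure faster than intermolecular Michael addition; proton exchange through the C7-protonated beta,gamma-enone interconverts the enolate geometries so that the reactive one is drained, C7 cannot attack C4 (four-membered ring), and high dilution disfavours oligomers.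

**Compound list**
1 | (S)-5-methylfuran-2(5H)-one | O=C1O[C@@H](C)C=C1 | starting material
2 | (3,4,5-trimethoxyphenyl)magnesium bromide | COc1cc([Mg]Br)cc(OC)c1OC | starting material
3 | trimethyl{[(4S,5S)-5-methyl-4-(3,4,5-trimethoxyphenyl)-4,5-dihydrofuran-2-yl]oxy}silane | C[Si](C)(C)OC1=C[C@@H](c2cc(OC)c(OC)c(OC)c2)[C@H](C)O1 | intermediate
4 | (4S,5S)-5-methyl-4-(3,4,5-trimethoxyphenyl)dihydrofuran-2(3H)-one | O=C1O[C@@H](C)[C@H](c2cc(OC)c(OC)c(OC)c2)C1 | intermediate
5 | (3R,4S,5S)-5-methyl-3-(prop-2-en-1-yl)-4-(3,4,5-trimethoxyphenyl)dihydrofuran-2(3H)-one | O=C1O[C@@H](C)[C@H](c2cc(OC)c(OC)c(OC)c2)[C@H]1CC=C | intermediate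
6 | 2-[(3R,4S,5S)-2-hydroxy-5-methyl-3-(prop-2-en-1-yl)-4-(3,4,5-trimethoxyphenyl)tetrahydrofuran-2-yl]-N-methoxy-N-methylacetamide (anomer mixture) | CON(C)C(=O)CC1(O)O[C@@H](C)[C@H](c2cc(OC)c(OC)c(OC)c2)[C@H]1CC=C | intermediate
7 | (E)-2-[(3R,4S,5S)-5-methyl-3-(prop-2-en-1-yl)-4-(3,4,5-trimethoxyphenyl)dihydrofuran-2(3H)-ylidene]-N-methoxy-N-methylacetamide | CON(C)C(=O)/C=C1/O[C@@H](C)[C@H](c2cc(OC)c(OC)c(OC)c2)[C@H]1CC=C | intermediate
8 | (E)-3-methoxy-1-[(3R,4S,5S)-5-methyl-3-(prop-2-en-1-yl)-4-(3,4,5-trimethoxyphenyl)dihydrofuran-2(3H)-ylidene]but-3-en-2-one | C=C(OC)C(=O)/C=C1/O[C@@H](C)[C@H](c2cc(OC)c(OC)c(OC)c2)[C@H]1CC=C | intermediate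
9 | potassium (1E)-3-methoxy-1-[(4R,5S)-5-methyl-3-(prop-2-en-1-yl)-4-(3,4,5-trimethoxyphenyl)-4,5-dihydrofuran-2-yl]buta-1,3-dien-2-olate | C=C(OC)/C([O-])=C\C1=C(CC=C)[C@@H](c2cc(OC)c(OC)c(OC)c2)[C@H](C)O1.[K+] | intermediate
10 | potassium (2S,3R,3aR)-5-methoxy-2-methyl-3a-(prop-2-en-1-yl)-3-(3,4,5-trimethoxyphenyl)-2,3,3a,4-tetrahydro-1-benzofuran-6-olate | C=CC[C@]12CC(OC)=C([O-])C=C1O[C@@H](C)[C@@H]2c1cc(OC)c(OC)c(OC)c1.[K+] | intermediate
11 | (2S,3R,3aR,5R)-5-methoxy-2-methyl-3a-(prop-2-en-1-yl)-3-(3,4,5-trimethoxyphenyl)-3,3a,4,5-tetrahydro-1-benzofuran-6(2H)-one | C=CC[C@]12C[C@@H](OC)C(=O)C=C1O[C@@H](C)[C@@H]2c1cc(OC)c(OC)c(OC)c1 | target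

**Total step count:** 5
**Longest linear sequence:** 5 steps (1 to 11)

**Steps most likely to fail**

Step 5 (proposed new method). The closure may stall if the enolate geometries do not interconvert, intermolecular Michael addition may outrun it, or the facial selectivity at C3a may be poor. The fallback uses known reactions only, sets out from lactone 5 and comes back at target 11. Commercial 3,3-dimethoxybutan-2-one is heated with catalytic p-TsOH·H2O while methanol distils, to give 3-methoxybut-3-en-2-one F1. The lithium enolate of 5 (LiN(i-Pr)2, THF, −78 °C) is added in Michael fashion to F1, anti to the aryl group, to give (3R,4R,5S)-3-(2-methoxy-3-oxobutyl)-5-methyl-3-(prop-2-en-1-yl)-4-(3,4,5-trimethoxyphenyl)dihydrofuran-2(3H)-one F2 with the quaternary carbon in place. KOt-Bu in THF then effects a Dieckmann-type condensation of the methyl ketone enolate onto the lactone carbonyl, which opens the lactone and gives (4R)-4-[(1R,2S)-2-hydroxy-1-(3,4,5-trimethoxyphenyl)propyl]-6-methoxy-4-(prop-2-en-1-yl)cyclohexane-1,3-dione F3. p-TsOH·H2O in toluene should close the enol ether between the secondary hydroxyl and the neighbouring ring carbonyl and equilibrate C5, giving 11.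

Step 3. Proton transfer from the lactone to the amide enolate, reversal of the addition on warming, or self-condensation of the enolate may return 5. The fallback sets out from 5 and comes back at 7, and forms the oxygen ring by oxa-Michael addition instead of condensation onto the lactone. Reduction with i-Bu2AlH (CH2Cl2, −78 °C) gives (3R,4S,5S)-5-methyl-3-(prop-2-en-1-yl)-4-(3,4,5-trimethoxyphenyl)tetrahydrofuran-2-ol F4. Ohira–Bestmann homologation (dimethyl (1-diazo-2-oxopropyl)phosphonate, K2CO3, MeOH) gives (2S,3S,4R)-4-ethynyl-3-(3,4,5-trimethoxyphenyl)hept-6-en-2-ol F5. Double deprotonation (n-BuLi, 2 equiv, THF, −78 °C) and C-acylation with N-methoxy-N-methylcarbamoyl chloride give (4R,5S,6S)-6-hydroxy-N-methoxy-N-methyl-4-(prop-2-en-1-yl)-5-(3,4,5-trimethoxyphenyl)hept-2-ynamide F6. Catalytic KOt-Bu in THF should then induce 5-exo-dig oxa-Michael addition of the hydroxyl to the ynamide, giving 7.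

Step 4. The organolithium may act as a base toward the gamma C–H of 7 or add in conjugate fashion, or the enol ether of 8 may be hydrolysed on work-up. The fallback sets out from 5 and comes back at 8, bringing in the four-carbon unit intact. The lithium enolate of commercial 3,3-dimethoxybutan-2-one (LiN(i-Pr)2, THF, −78 °C; only the acetyl methyl can enolize) is added to 5 to give 1-[(3R,4S,5S)-2-hydroxy-5-methyl-3-(prop-2-en-1-yl)-4-(3,4,5-trimethoxyphenyl)tetrahydrofuran-2-yl]-3,3-dimethoxybutan-2-one F7. p-TsOH·H2O (cat.) with 4 Å MS in CH2Cl2 dehydrates it to (E)-3,3-dimethoxy-1-[(3R,4S,5S)-5-methyl-3-(prop-2-en-1-yl)-4-(3,4,5-trimethoxyphenyl)dihydrofuran-2(3H)-ylidene]butan-2-one F8. Me3SiOTf and i-Pr2NEt (CH2Cl2, 0 °C) should then convert the dimethyl ketal into the methyl enol ether, giving 8.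

**Further compounds**
F1 | step 5 | 3-methoxybut-3-en-2-one | CC(=O)C(=C)OC
F2 | step 5 | (3R,4R,5S)-3-(2-methoxy-3-oxobutyl)-5-methyl-3-(prop-2-en-1-yl)-4-(3,4,5-trimethoxyphenyl)dihydrofuran-2(3H)-one (both configurations at the methoxy-bearing carbon) | C=CC[C@]1(CC(OC)C(C)=O)C(=O)O[C@@H](C)[C@@H]1c1cc(OC)c(OC)c(OC)c1
F3 | step 5 | (4R)-4-[(1R,2S)-2-hydroxy-1-(3,4,5-trimethoxyphenyl)propyl]-6-methoxy-4-(prop-2-en-1-yl)cyclohexane-1,3-dione | C=CC[C@@]1(CC(OC)C(=O)CC1=O)[C@@H](c1cc(OC)c(OC)c(OC)c1)[C@H](C)O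
F4 | step 3 | (3R,4S,5S)-5-methyl-3-(prop-2-en-1-yl)-4-(3,4,5-trimethoxyphenyl)tetrahydrofuran-2-ol (anomer mixture) | OC1O[C@@H](C)[C@H](c2cc(OC)c(OC)c(OC)c2)[C@H]1CC=C
F5 | step 3 | (2S,3S,4R)-4-ethynyl-3-(3,4,5-trimethoxyphenyl)hept-6-en-2-ol | C#C[C@H](CC=C)[C@@H](c1cc(OC)c(OC)c(OC)c1)[C@H](C)O
F6 | step 3 | (4R,5S,6S)-6-hydroxy-N-methoxy-N-methyl-4-(prop-2-en-1-yl)-5-(3,4,5-trimethoxyphenyl)hept-2-ynamide | CON(C)C(=O)C#C[C@H](CC=C)[C@@H](c1cc(OC)c(OC)c(OC)c1)[C@H](C)O
F7 | step 4 | 1-[(3R,4S,5S)-2-hydroxy-5-methyl-3-(prop-2-en-1-yl)-4-(3,4,5-trimethoxyphenyl)tetrahydrofuran-2-yl]-3,3-dimethoxybutan-2-one (anomer mixture) | CC(OC)(OC)C(=O)CC1(O)O[C@@H](C)[C@H](c2cc(OC)c(OC)c(OC)c2)[C@H]1CC=C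
F8 | step 4 | (E)-3,3-dimethoxy-1-[(3R,4S,5S)-5-methyl-3-(prop-2-en-1-yl)-4-(3,4,5-trimethoxyphenyl)dihydrofuran-2(3H)-ylidene]butan-2-one | CC(OC)(OC)C(=O)/C=C1/O[C@@H](C)[C@H](c2cc(OC)c(OC)c(OC)c2)[C@H]1CC=C
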